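The numbers in the tables are calculated with made-up constants.

| setting | midnight | dusk | flask |
|---|---|---|---|
| substrate | 0.091 M | 0.091 M | 0.091 M |
| coupling partner | 0.10 M | 0.10 M | 0.100 M |
| free catalyst | 0.10 mM | 0.10 mM | 0.10 mM |
| temperature | 70 °C | 76 °C | 70 °C |
| remark | the very flask that is asked about, followed so far | run made earlier |  |
| time |  |  | 4.0 d |

- midnight (time / h: target / %): 8.00: 55.3; 12.0: 56.6; 20.0: 54.8; 25.0: 50.7; 40.0: 46.2; 60.0: 37.2; 96.0: 35.2
- dusk (time / h: target / %): 8.00: 52.3; 12.0: 47.3; 20.0: 44.1; 25.0: 41.5; 40.0: 35.2; 60.0: 36.0; 96.0: 34.6

(readings scatter by 1 percentage point)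

- Saturday's: at 4.0 d add coupling partner, 50.0% of the amount charged, then wait 30 h
- Friday's: at 4.0 d raise the temperature by 15 K, then wait 30 h
- Monday's: change nothing and wait 30 h more
- Sunday's: at 4.0 d add free catalyst, 50.0% of the amount charged, then wait 30 h

- what is added takes up no volume worth counting
- a reading or a percentage of target counts all its forms, free or not

* target, in percent of the substrate first charged, at 4.0 d
* the remedy with the largest gain of target, or "none" below 2 percentage points (Saturday's / Friday's / Monday's / Sunday's / none)
* target present, in percent of the substrate first charged, after Saturday's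
* target present, in percent of the substrate first charged, after Sunday's

1. The easy step came first: I took the midnight flask's highest reading, 56.6%, and its last, 35.2%. The dusk run ended at 35.2%, 36.0% and 34.6%, flat against a scatter of 1 percentage point, so I treated both runs as stopped. Two amounts can then stand in for two rates, and time drops out.

2. I defined the loss ratio, 0.608 in the midnight run, as target lost after the peak over target kept at the end. If the fall is reversible, this ratio is a rough stand-in for forward rate over back rate, with no concentration in it, and it reads low if some target had already been lost by the peak. So I expected adding catalyst, adding coupling partner or waiting to leave target near its last reading.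

3. That left Friday's. The dusk run gave 0.512, lower than midnight's. This was weak evidence, since dusk's peak may precede its first reading. Stretching that trend by a constant factor per kelvin over the rise of 15 K gave 0.395. Midnight's peak divided by one plus that ratio gave 40.6% of target. I committed to Friday's, with a gain of about 5.4 points.

4. The forecast said 35.2% now (range 33.8% to 36.6%), 35.2% after Saturday's, 35.2% after Sunday's, and best: none, holding that “Heat changes little”. We parted on Friday's.

5. The flask gave 35.4% now, 34.5% after Saturday's, 34.5% after Sunday's, and best: Friday's, gaining 6.8 points.

    catalyst intermediate B → catalyst intermediate C (k = 819 h⁻¹, Ea = 74.0 kJ mol⁻¹)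
    coupling partner + free catalyst → catalyst intermediate A (k = 5870 M⁻¹ h⁻¹, Ea = 51.0 kJ mol⁻¹)
    target ⇌ isomer of the product (K = 0.960, k = 0.0181 h⁻¹, Ea = 110 kJ mol⁻¹, ΔH = −34.0 kJ mol⁻¹)
    substrate + catalyst intermediate A ⇌ catalyst intermediate B (K = 15.0 M⁻¹, k = 4750 M⁻¹ h⁻¹, Ea = 67.0 kJ mol⁻¹, ΔH = −53.0 kJ mol⁻¹)
    catalyst intermediate C → free catalyst + target (k = 5830 h⁻¹, Ea = 85.0 kJ mol⁻¹)
    crystals ⇌ target, rate k6*(cs6 - [target]) while solid is left; crystals form when [target] > cs6 (solubility = 41.0 mM, k = 57.0 h⁻¹)
    2 substrate → self-condensation product (k = 1.33 M⁻¹ h⁻¹, Ea = 88.0 kJ mol⁻¹)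
    (constants at 70 °C)

6. The parting lay in the balance of target and isomer of the product, which relaxes with a half-life of 18.8 h, short against 4.0 d. This is thermodynamic control. With that step taken away, the gain from Friday's falls from 6.8 points to 0 points.

7. The neighbour flask, with 0.36 M of substrate, has 0.278 equiv of coupling partner. Taking that share as target plus isomer of the product and dividing by one plus the loss ratio gave 17.3% of target. The computed flask holds 18.7%.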